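Retrosynthetic overview
1. 16 ⇒ 15 ⇒ 12 ⇒ 10: the 8-prenyl group comes last. MOM removal follows a Eu(fod)3-catalysed Claisen–Cope shift of a prenyl group from O-5 via C-6 to C-8, because this alkene would not survive the hydrogenation that finishes ring D.
2. 10 ⇒ 9 ⇒ 5 + prenal (6): ring D is made by a formal [3+3] annulation. It joins the three-atom edge O-4'/C-4'/C-3' of ring B to the chain CHO–CH=C(CH3)2 and forms the C-3'–C and O-4'–C(CH3)2 bonds in one operation at the chromene level. The extra C=C is removed in the hydrogenation that also frees 5-OH.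
3. Enabling feature: ring B is a para-substituted phenol. Its single free oxygen O-4' lies between two equivalent ortho C–H carbons (C-3', C-5'), the para carbon is blocked by C-2 of ring C, and ring D ends in a non-stereogenic O–C(CH3)2 carbon that maps onto the β,β-dimethyl end of the enal.
4. 5 ⇒ 3 + 4: ring B and the C-2 stereocentre come from a rhodium/chiral diene 1,4-addition of 4-hydroxyphenylboronic acid to the doubly protected chromone.
5. Ring order: rings A and C are bought with chromone 1, ring B is attached in step 3, ring D is closed in step 4.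

Key step: step 4

Assumption: flavonoid numbering is used (ring A = C-5 to C-8, ring C = pyranone, ring B = 2-aryl group with primed numbers, ring D = dimethylpyran ring), and 5,7-dihydroxychromone and (S,S)-Ph-bod* = (1S,4S)-2,5-diphenylbicyclo[2.2.2]octa-2,5-diene are taken as catalogue items.

Step 1
Reactants: 1 5,7-dihydroxy-4H-chromen-4-one
Product: 2 5-hydroxy-7-(methoxymethoxy)-4H-chromen-4-one
Conditions: MOMCl (1.1 equiv), i-Pr2NEt, CH2Cl2/DMF, 0 °C to rt
Reagents that add atoms: chloromethyl methyl ether (MOMCl), COCCl
Why: Williamson-type O-alkylation with an α-chloro ether, in which the acidic, unhindered 7-OH reacts while the 5-OH stays locked in its hydrogen bond to the C-4 carbonyl and is left untouched by one equivalent of reagent under amine base.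

Step 2
Reactants: 2 5-hydroxy-7-(methoxymethoxy)-4H-chromen-4-one
Product: 3 5-(benzyloxy)-7-(methoxymethoxy)-4H-chromen-4-one
Conditions: BnBr, K2CO3, DMF, 60 °C
Reagents that add atoms: benzyl bromide, BrCc1ccccc1
Why: Williamson ether synthesis, in which carbonate in warm DMF breaks the 5-OH/C=O chelate and benzylates it, capping the last hydroxyl of ring A for steps 3 and 4 with a group that step 5 removes at no extra cost.

Step 3
Reactants: 3 5-(benzyloxy)-7-(methoxymethoxy)-4H-chromen-4-one; 4 4-hydroxyphenylboronic acid
Product: 5 (2S)-5-(benzyloxy)-2-(4-hydroxyphenyl)-7-(methoxymethoxy)chroman-4-one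
Conditions: [RhCl(C2H4)2]2 (2.5 mol %), (S,S)-Ph-bod* (5.5 mol %), KOH (10 mol %), 4 (2.5 equiv), dioxane/H2O (10:1), 40 °C
Reagents that add atoms: none
Why: Hayashi–Miyaura asymmetric 1,4-addition, a reaction type shown on 5,7-dialkoxychromones, in which the aryl complex of monovalent rhodium inserts the C-2=C-3 bond on the face left open by the phenyl groups of the C2-symmetric diene and the oxa-π-allyl rhodium enolate is hydrolysed, so the ligand sets C-2; the (S,S)-diene, which gives (S)-3-arylcyclohexanones through the spatially same enone face, is expected to give 2S (the antipodal ligand is equally available should the sense prove opposite), and the excess boronic acid buffers the little KOH so that ring C of the product is not opened.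

Step 4
Reactants: 5 (2S)-5-(benzyloxy)-2-(4-hydroxyphenyl)-7-(methoxymethoxy)chroman-4-one; 6 3-methylbut-2-enal (prenal)
Product: 9 (2S)-5-(benzyloxy)-2-(2,2-dimethyl-2H-chromen-6-yl)-7-(methoxymethoxy)chroman-4-one, via benzodioxaborin 7 (not isolated), via ortho-quinone methide 8 (not isolated)
Conditions: PhB(OH)2 (1.2 equiv), 6 (2 equiv), AcOH, toluene, reflux, Dean–Stark trap; aqueous work-up
Reagents that add atoms: none
Why: PhB(OH)2 esterifies the only free phenol (O-4' of ring B) and binds prenal, so the aldehyde carbon is handed through a six-membered cyclic transition state to the ortho carbon C-3' (aryl–C bond) and the resulting carbinol is held as benzodioxaborin 7; at reflux 7 expels the PhB=O unit by cycloreversion to the vinylogous ortho-quinone methide 8, whose 1-oxatriene O-4'=C-4'–C-3'=CH–CH=C(CH3)2 closes to chromene 9 (O–C(CH3)2 bond) with rearomatisation of ring B. The closest known reaction type is the phenylboronic acid-mediated one-pot synthesis of 2H-chromenes from phenols and α,β-unsaturated aldehydes, a formal [3+3] annulation made of templated ortho-hydroxyalkylation, dehydration and electrocyclisation. Ring D is closed by a thermal disrotatory oxa-6π electrocyclisation and not by an ionic 6-endo attack, so no carbocation and no strong acid ever meet the MOM acetal, the benzyl ether or ring C. No lasting stereocentre is made, since the carbinol carbon of 7 becomes sp2 in 8 and the oxygen-bearing carbon of ring D carries two methyl groups, and C-2 should stay S because the medium is free of base and only weakly acidic, which keeps the retro-oxa-Michael opening of ring C out of reach. The step needs chemoselectivity for ring B over the much more electron-rich ring A and regioselectivity within ring B: the first is secured because C–C bond formation is intramolecular within the boronate of the single free OH while O-5 and O-7 are capped, the second because C-3' and C-5' are exchanged by rotation about the C-2–C-1' bond and the para position is filled by C-2, so that only one annulation product can arise. Attack at the carbonyl carbon of the enal instead of conjugate addition follows from activation of the aldehyde oxygen by boron, the water formed is removed azeotropically, and PhB(OH)2 is returned on aqueous work-up.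

Step 5
Reactants: 9 (2S)-5-(benzyloxy)-2-(2,2-dimethyl-2H-chromen-6-yl)-7-(methoxymethoxy)chroman-4-one
Product: 10 (2S)-2-(2,2-dimethylchroman-6-yl)-5-hydroxy-7-(methoxymethoxy)chroman-4-one
Conditions: H2 (1 atm), Pd/C (10 %), EtOAc, rt
Reagents that add atoms: none
Why: Heterogeneous catalytic hydrogenation does two jobs at once, saturation of the cis-disubstituted styrene-type C=C of ring D (bringing it to the chroman level) and hydrogenolysis of the benzyl ether at O-5, while the MOM ether, the electron-rich aryl ketone and the C-2 stereocentre are not touched at one atmosphere in a neutral solvent.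

Step 6
Reactants: 10 (2S)-2-(2,2-dimethylchroman-6-yl)-5-hydroxy-7-(methoxymethoxy)chroman-4-one; 11 3-methylbut-2-en-1-ol (prenol)
Product: 12 (2S)-2-(2,2-dimethylchroman-6-yl)-7-(methoxymethoxy)-5-(3-methylbut-2-enyloxy)chroman-4-one
Conditions: PPh3, DIAD, THF, 0 °C to rt
Reagents that add atoms: none
Why: Mitsunobu etherification, known for the chelated 5-OH of 7-O-protected flavanones, in which the primary allylic oxyphosphonium ion of prenol is displaced in SN2 fashion by O-5 under essentially neutral conditions, avoiding base-induced opening of ring C and hence racemisation.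

Step 7
Reactants: 12 (2S)-2-(2,2-dimethylchroman-6-yl)-7-(methoxymethoxy)-5-(3-methylbut-2-enyloxy)chroman-4-one
Product: 15 (2S)-2-(2,2-dimethylchroman-6-yl)-5-hydroxy-7-(methoxymethoxy)-8-(3-methylbut-2-enyl)chroman-4-one, via ortho-dienone 13 (not isolated), via para-dienone 14 (not isolated)
Conditions: Eu(fod)3 (10 mol %), PhCl, 85 °C
Reagents that add atoms: none
Why: Tandem aromatic Claisen–Cope rearrangement catalysed by the oxophilic chelate of trivalent europium, precedented on 5-O-prenylated flavanones and flavonols, in which Eu binds O-5 and the C-4 carbonyl, the first [3,3] shift places a 1,1-dimethylallyl group on C-6 (the only free ortho carbon), compression between C-5=O and the 7-OMOM group drives the second [3,3] shift to C-8 (para to O-5), and tautomerisation gives the chelated phenol, the transient sp3 ring carbons being erased and C-2 left untouched.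

Step 8
Reactants: 15 (2S)-2-(2,2-dimethylchroman-6-yl)-5-hydroxy-7-(methoxymethoxy)-8-(3-methylbut-2-enyl)chroman-4-one
Product: 16 euchrenone a16, (2S)-2-(2,2-dimethylchroman-6-yl)-5,7-dihydroxy-8-(3-methylbut-2-enyl)chroman-4-one
Conditions: HCl (aq, cat.), MeOH, 40 °C
Reagents that add atoms: none
Why: Acid-catalysed acetal exchange (MOM cleavage) in methanol, routinely used on 8-prenylated flavonoids, works because the acetal is far more acid-labile than the trisubstituted alkene, so mild acid and short contact free the 7-OH without hydroalkoxylation of the prenyl group, and an acidic medium does not racemise C-2.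

Compound list
1 | 5,7-dihydroxy-4H-chromen-4-one (5,7-dihydroxychromone) | O=c1ccoc2cc(O)cc(O)c12 | starting material
2 | 5-hydroxy-7-(methoxymethoxy)-4H-chromen-4-one | O=c1ccoc2cc(OCOC)cc(O)c12 | intermediate
3 | 5-(benzyloxy)-7-(methoxymethoxy)-4H-chromen-4-one | O=c1ccoc2cc(OCOC)cc(OCc3ccccc3)c12 | intermediate
4 | 4-hydroxyphenylboronic acid | OB(O)c1ccc(O)cc1 | starting material
5 | (2S)-5-(benzyloxy)-2-(4-hydroxyphenyl)-7-(methoxymethoxy)chroman-4-one | O=C1C[C@@H](c2ccc(O)cc2)Oc2cc(OCOC)cc(OCc3ccccc3)c12 | intermediate
6 | 3-methylbut-2-enal (prenal) | CC(C)=CC=O | starting material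
7 | benzodioxaborin: (2S)-5-(benzyloxy)-7-(methoxymethoxy)-2-[4-(2-methylprop-1-enyl)-2-phenyl-4H-1,3,2-benzodioxaborinin-6-yl]chroman-4-one, both epimers at the carbinol carbon | O=C1C[C@@H](c2ccc3OB(c4ccccc4)OC(C=C(C)C)c3c2)Oc2cc(OCOC)cc(OCc3ccccc3)c12 | intermediate
8 | ortho-quinone methide: (2S)-5-(benzyloxy)-7-(methoxymethoxy)-2-[3-(3-methylbut-2-enylidene)-4-oxocyclohexa-1,5-dien-1-yl]chroman-4-one | O=C1C[C@@H](C2=CC(=CC=C(C)C)C(=O)C=C2)Oc2cc(OCOC)cc(OCc3ccccc3)c12 | intermediate
9 | (2S)-5-(benzyloxy)-2-(2,2-dimethyl-2H-chromen-6-yl)-7-(methoxymethoxy)chroman-4-one | O=C1C[C@@H](c2ccc3OC(C)(C)C=Cc3c2)Oc2cc(OCOC)cc(OCc3ccccc3)c12 | intermediate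
10 | (2S)-2-(2,2-dimethylchroman-6-yl)-5-hydroxy-7-(methoxymethoxy)chroman-4-one | O=C1C[C@@H](c2ccc3OC(C)(C)CCc3c2)Oc2cc(OCOC)cc(O)c12 | intermediate
11 | 3-methylbut-2-en-1-ol (prenol) | CC(C)=CCO | starting material
12 | (2S)-2-(2,2-dimethylchroman-6-yl)-7-(methoxymethoxy)-5-(3-methylbut-2-enyloxy)chroman-4-one | O=C1C[C@@H](c2ccc3OC(C)(C)CCc3c2)Oc2cc(OCOC)cc(OCC=C(C)C)c12 | intermediate
13 | ortho-dienone: (2S)-2-(2,2-dimethylchroman-6-yl)-7-(methoxymethoxy)-6-(2-methylbut-3-en-2-yl)-2,3-dihydrochromene-4,5(6H)-dione, both C-6 epimers | O=C1C[C@@H](c2ccc3OC(C)(C)CCc3c2)OC2=C1C(=O)C(C(C)(C)C=C)C(OCOC)=C2 | intermediate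
14 | para-dienone: (2S)-2-(2,2-dimethylchroman-6-yl)-7-(methoxymethoxy)-8-(3-methylbut-2-enyl)-2,3-dihydrochromene-4,5(8H)-dione, both C-8 epimers | O=C1C[C@@H](c2ccc3OC(C)(C)CCc3c2)OC2=C1C(=O)C=C(OCOC)C2CC=C(C)C | intermediate
15 | (2S)-2-(2,2-dimethylchroman-6-yl)-5-hydroxy-7-(methoxymethoxy)-8-(3-methylbut-2-enyl)chroman-4-one | O=C1C[C@@H](c2ccc3OC(C)(C)CCc3c2)Oc2c(CC=C(C)C)c(OCOC)cc(O)c12 | intermediate
16 | euchrenone a16, (2S)-2-(2,2-dimethylchroman-6-yl)-5,7-dihydroxy-8-(3-methylbut-2-enyl)chroman-4-one | CC(C)=CCc1c(O)cc(O)c2c1O[C@H](c1ccc3c(c1)CCC(C)(C)O3)CC2=O | target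

Total step count: 8. Longest linear sequence: 8 steps (1 to 16).

Steps most likely to fail

Step 4 (key step).
- What may go wrong: slow templated attack of the mono-oxygenated, only moderately nucleophilic ring B on the enal; self-condensation of prenal; gradual loss of configurational purity at C-2 through reversible opening of ring C during the long reflux.
- Fallback: ring D is made before the stereocentre exists. The fallback sets out from 3 and returns at 10.
- 4-Bromophenol and isoprene are joined by acid-catalysed Friedel–Crafts prenylation/hydroalkoxylation (AgOTf cat., ClCH2CH2Cl, 40 °C) to 6-bromo-2,2-dimethylchroman F1.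
- Bromine–lithium exchange (n-BuLi, THF, −78 °C), B(Oi-Pr)3 and aqueous acid give (2,2-dimethylchroman-6-yl)boronic acid F2.
- F2 is added to chromone 3 under the conditions of step 3 to give (2S)-5-(benzyloxy)-2-(2,2-dimethylchroman-6-yl)-7-(methoxymethoxy)chroman-4-one F3.
- Hydrogenolysis of the benzyl ether (H2, Pd/C, EtOAc) then gives 10.

Step 3.
- What may go wrong: protodeboronation of the electron-rich boronic acid; slow insertion of the electron-rich, peri-substituted chromone; poor facial selectivity; opening of ring C of the free-phenol product triggered by the basic aqueous medium.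
- Fallback: the phenol is carried masked, and C–C bond formation is moved from the rhodium aryl/oxa-π-allyl cycle to a base-free carbopalladation–protonolysis cycle of cationic divalent palladium. The fallback sets out from 3 and returns at 5.
- Commercial 4-(tert-butyldimethylsilyloxy)phenylboronic acid is added to 3 with Pd(OCOCF3)2, t-BuPyOx (by the cyclohexenone analogy the (R)-ligand for 2S), NH4PF6 and H2O in ClCH2CH2Cl at 60 °C. This gives (2S)-5-(benzyloxy)-2-[4-(tert-butyldimethylsilyloxy)phenyl]-7-(methoxymethoxy)chroman-4-one F4.
- Et3N·3HF in THF at 0 °C then frees the phenol and gives 5.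

Step 7.
- What may go wrong: arrest of the cascade after the first [3,3] shift by tautomerisation of the ortho-dienone, which leaves the reverse-prenyl group on C-6; Lewis acid-induced loss of the prenyl group from O-5.
- Fallback: Friedel–Crafts chemistry replaces the sigmatropic chemistry. The fallback sets out from 10 and returns at 16.
- The MOM group is removed first (HCl cat., MeOH, 40 °C) to give (2S)-2-(2,2-dimethylchroman-6-yl)-5,7-dihydroxychroman-4-one F5.
- The phloroglucinol-type ring A of F5 is then C-prenylated directly with 2-methylbut-3-en-2-ol and BF3·OEt2 in dioxane at rt. The C-8 product 16 is separated by chromatography from material alkylated at C-6.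

Further compounds
F1 | step 4 | 6-bromo-2,2-dimethylchroman | CC1(C)CCc2cc(Br)ccc2O1
F2 | step 4 | (2,2-dimethylchroman-6-yl)boronic acid | CC1(C)CCc2cc(B(O)O)ccc2O1
F3 | step 4 | (2S)-5-(benzyloxy)-2-(2,2-dimethylchroman-6-yl)-7-(methoxymethoxy)chroman-4-one | O=C1C[C@@H](c2ccc3OC(C)(C)CCc3c2)Oc2cc(OCOC)cc(OCc3ccccc3)c12
F4 | step 3 | (2S)-5-(benzyloxy)-2-[4-(tert-butyldimethylsilyloxy)phenyl]-7-(methoxymethoxy)chroman-4-one | O=C1C[C@@H](c2ccc(O[Si](C)(C)C(C)(C)C)cc2)Oc2cc(OCOC)cc(OCc3ccccc3)c12
F5 | step 7 | (2S)-2-(2,2-dimethylchroman-6-yl)-5,7-dihydroxychroman-4-one | O=C1C[C@@H](c2ccc3OC(C)(C)CCc3c2)Oc2cc(O)cc(O)c12
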